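The data come from a simulation for an exercise; the scatter is artificial.

If one reagent makes one target, 20.0 % of the starting material finds no reagent in these recipes, since the reagent charge is 80.0 % of the starting-material charge. On that assumption reagent is the likely limiting reagent, and second substrate and third substrate, at 20.0 % and 200 % of the starting-material charge in amber, red, green and violet, may ask for reagent too.

| setting | delta | amber | red | green | violet |
|---|---|---|---|---|---|
| starting material | 0.081 M | 0.081 M | 0.081 M | 0.081 M | 0.081 M |
| reagent | 0.0648 M | 0.0648 M | 0.0648 M | 0.0648 M | 0.0648 M |
| second substrate | 0.032 M | 0.0162 M | 0.0162 M | 0.0162 M | 0.0162 M |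
| third substrate | 0.162 M | 0.162 M | 0.162 M | 0.162 M | 0.162 M |
| temperature | 55 °C |  | 55 °C | 30 °C | 80 °C |
| remark | run made earlier | at 30 °C until 8.0 h, from then on at 80 °C |  |  |  |
| time |  | 12 h | 12 h | 12 h | 12 h |

- delta (time / h: target / %, starting material / %): 0.500: 3.1, 94.2; 1.00: 8.4, 93.9; 1.50: 9.9, 90.0; 2.00: 9.6, 88.1; 2.50: 11.4, 86.2; 3.00: 13.2, 84.7; 4.00: 16.8, 83.3

(scatter of a reading: 1 percentage point)

- what was read earlier has a scatter of 1 percentage point, one standard deviation
- the earlier runs do not show what temperature does; that part of a forecast is a guess

- which flask leads in amount of target, in percent of the starting material charged ("all alike" within 1.5 percentage points) (amber / red / green / violet / all alike)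
- how much target is there at the end, in percent of the starting material charged: amber
- how much target is there at the end, in percent of the starting material charged: red
- how much target is there at the end, in percent of the starting material charged: green
- how much target is there at the end, in percent of the starting material charged: violet

The delta run gives its pace in two ways, from different species. Over 4.00 h the target reading gives a gain of 0.0420 h⁻¹ of the charge, and the starting-material reading gives a loss of 0.0418 h⁻¹. Within a scatter of 1 percentage point, these two readings of the delta run agree with starting material going to target one for one, and that pace is trusted.

Two ways to the end of red then part. Carried in a straight line through 12 h, the delta pace gives 50.4 %. If the reagent is instead used up one for one and divided among starting material, second substrate and third substrate in proportion to their amounts, as like rate constants divide it from start to finish, each receives the reagent share 25.0 %, the fraction of its own charge that the reagent can serve. That share is the reckoning's mark for target formed, counted before any later loss. On that assumption the line is the one that cheats, because it claims twice that share from a pace read over the first third of the time. This reckoning therefore commits to about 25.0 % formed in red. The readings are silent on temperature, so the split in the hot and cold flasks remains a guess.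

The forecast gives amber 18.5 %, red 16.5 %, green 6 % and violet 19 %, with violet in the lead: “Violet barely leads amber, unless the target degrades when hot.” Its figure for target in red lies below the 25.0 % formed that is reckoned here.

The flasks end at amber 16.8 %, red 22.8 %, green 14.2 % and violet 6.72 %, so red leads.

    starting material + reagent → target (k = 6.26 M⁻¹ h⁻¹, Ea = 56.0 kJ mol⁻¹)
    second substrate + reagent → second product (k = 41.2 M⁻¹ h⁻¹, Ea = 56.0 kJ mol⁻¹)
    third substrate + reagent → third product (k = 7.31 M⁻¹ h⁻¹, Ea = 82.0 kJ mol⁻¹)
    starting material → decomposition product (k = 2.16 × 10⁻⁴ h⁻¹, Ea = 128 kJ mol⁻¹)
    starting material + target → side product (k = 1.58 M⁻¹ h⁻¹, Ea = 72.0 kJ mol⁻¹)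
    (constants at 80 °C)

In violet, target plus half of the side product, whose percentages count two, comes to 19.5 %, a little below the share, with reagent at 0 %. Half of that formation in violet is over by 0.367 h, whereas target in violet has a half-life of 8.0 h by its step with starting material at 12.0 h, and the 12 h of the run span 1.50 such half-lives.

A violet flask charged with 0.16 M of reagent has a share of 61.7 %. It ends with 32.9 % of target and 42.5 % of side product, which makes 54.1 % formed.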